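**Retrosynthetic overview**

1. Target 18 ← racemate 17 (resolution) ← hemiketal 14 (acidic MeOH sets the ketal carbon C-6 under equilibration and exchanges the ester).
2. The 1,2-dioxine ring of 14 is made from the four-membered carbocycle of cyclobutenol 12 by insertion of O2 into one ring bond. Ring carbons C1, C2, C3, C4 of 12 become C-3, C-6, C-5, C-4 of the dioxine.
3. Enabling feature: in the strained cyclobut-3-ene ring of 12 the tertiary carbinol carbon C2 (OH, hexadecyl) is bonded to the allylic sp3 carbon C1 (H, CH2CO2t-Bu). An alkoxy radical on C2 should cleave C1–C2 selectively, and the ring cis-alkene C3=C4 is handed on as the Z alkene that ring closure needs.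
4. 12 ← hexadecylmagnesium bromide 11 + cyclobutenone 9 (C16 and C6 halves joined at the fully substituted carbon). 9 ← cyclobutanone 1 by hydrazone alkylation with 3 and α,β-dehydrogenation.
5. Ring order: cyclobutane (purchased) → cyclobutene (step 3) → 3,6-dihydro-1,2-dioxine (step 5, four- to six-membered).

Key step: step 5

Assumption: the radical oxygenation cannot set the absolute configuration at C-3, so the peroxide is carried as a racemate and resolved in step 7; racemic or diastereomeric intermediates are written without stereodescriptors.

**Step 1**
Reactants: 1 cyclobutanone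
Product: 2 cyclobutanone N,N-dimethylhydrazone
Conditions: Me2NNH2, AcOH (cat.), EtOH, 60 °C
Reagents that add atoms: N,N-dimethylhydrazine, CN(C)N
Why: Acid-catalysed condensation (hydrazone formation) is clean for the unhindered strained ketone and gives a derivative that can be mono-alkylated, which the self-condensing lithium enolate of cyclobutanone cannot.

**Step 2**
Reactants: 2 cyclobutanone N,N-dimethylhydrazone; 3 tert-butyl bromoacetate
Product: 6 tert-butyl 2-(2-oxocyclobutyl)acetate (racemic), via lithiated hydrazone 4 (not isolated), via alkylated hydrazone 5 (not isolated)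
Conditions: LiN(i-Pr)2, THF, −78 to 0 °C; 3, −78 °C to rt; then aq. oxalic acid, Et2O, rt
Reagents that add atoms: water, O
Why: Corey–Enders hydrazone alkylation: the lithium azaenolate reacts once at carbon with the reactive α-bromo ester, the tert-butyl ester is inert to the amide base, and two-phase oxalic acid hydrolysis frees the ketone without touching the ester; the new α-stereocentre is racemic, which is acceptable because step 5 turns this carbon into a planar radical.

**Step 3**
Reactants: 6 tert-butyl 2-(2-oxocyclobutyl)acetate
Product: 9 tert-butyl 2-(2-oxocyclobut-3-en-1-yl)acetate (racemic), via lithium enolate 7 (not isolated), via sulfilimine adduct 8 (not isolated)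
Conditions: LiN(i-Pr)2, THF, −78 °C; PhS(Cl)=N-t-Bu, −78 °C; cold aqueous work-up, used at once as a cold solution
Reagents that add atoms: none
Why: Mukaiyama α,β-dehydrogenation of a ketone: kinetic deprotonation occurs at the unsubstituted α'-CH2, the enolate is sulfenylated at carbon, and sulfilimine 8 undergoes syn-elimination at −78 °C with the only β-hydrogens available (ring CH2), so the double bond is placed away from the substituted carbon and the heat-sensitive cyclobutenone is never warmed.

**Step 4**
Reactants: 9 tert-butyl 2-(2-oxocyclobut-3-en-1-yl)acetate; 10 1-bromohexadecane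
Product: 12 tert-butyl 2-(2-hexadecyl-2-hydroxycyclobut-3-en-1-yl)acetate (mixture of two racemic diastereomers), via hexadecylmagnesium bromide 11 (not isolated)
Conditions: 10, Mg, THF, 45 °C; then LaCl3·2LiCl, 9, THF, −78 °C; aq. NH4Cl at −78 °C
Reagents that add atoms: none
Why: Grignard 1,2-addition to a ketone, with LaCl3·2LiCl to suppress conjugate addition and enolisation: the strained ring ketone is far more electrophilic than the hindered tert-butyl ester, which is also too hindered to lactonise with the new alkoxide, and the two halves of the molecule are joined at the fully substituted carbinol carbon; the carbinol centre forms as a diastereomer mixture that is used as such because step 5 erases the difference, and the cold quench prevents oxy-anion-accelerated opening of the cyclobutene.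

**Step 5**
Reactants: 12 tert-butyl 2-(2-hexadecyl-2-hydroxycyclobut-3-en-1-yl)acetate
Product: 14 tert-butyl 2-(6-hexadecyl-6-hydroxy-3,6-dihydro-1,2-dioxin-3-yl)acetate (racemic; mixture of hemiketal epimers), via hydroperoxy enone 13 (not isolated)
Conditions: Co(acac)2 (20 mol %), O2 (1 atm), MeCN, 25 °C, dark
Reagents that add atoms: dioxygen, O=O
Why: Proposed new method: divalent cobalt is oxidised by O2 to a trivalent cobalt peroxo species that exchanges a ligand for the tertiary alcohol and releases the alkoxy radical; strain-driven β-scission then breaks ring bond C1–C2 (the only β-bond whose cleavage gives a stabilised, allylic radical conjugated with the new enone, since C2–C3 would give a vinyl radical and the exocyclic bond relieves no strain) and the resulting Z-configured γ-keto allyl radical is trapped by triplet O2 at C1, reduced to hydroperoxide 13 and closed onto the ketone. The closest known reaction types are the Co(acac)2/O2 oxidative ring expansion of saturated cyclobutanols to 1,2-dioxan-3-ols and the Mn(acac)3-catalysed aerobic conversion of cyclopropanols into 1,2-dioxolan-3-ols; the cyclobut-2-enol case, with its allylic radical, is the extension proposed here. The dioxine ring closes by 6-exo-trig addition of the hydroperoxide oxygen to the C=O group (peroxyhemiketalisation), which is possible only because the cis geometry of the ring alkene is carried into the open chain. Of the two new stereocentres, C-3 arises from a planar radical without control (racemic, resolved in step 7) and the hemiketal carbon C-6 is an equilibrating anomeric centre that is fixed only in step 6. The step needs regioselective ring cleavage and retention of the Z alkene; the position of the alkoxy radical on the hexadecyl-bearing carbon, the allylic nature of C1 and trapping by O2 at high concentration (faster than rotation of the allyl radical and faster than 1,5-hydrogen transfer from the chain) should secure both, and both diastereomers of 12 converge on the same radical.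

**Step 6**
Reactants: 14 tert-butyl 2-(6-hexadecyl-6-hydroxy-3,6-dihydro-1,2-dioxin-3-yl)acetate
Product: 17 methyl 2-[(3S*,6R*)-6-hexadecyl-6-methoxy-3,6-dihydro-1,2-dioxin-3-yl]acetate (racemate; methoxy group trans to the acetate arm), via methoxy ketal tert-butyl ester 15 (not isolated), via methoxy ketal acid 16 (not isolated)
Conditions: HCl (1.25 M in MeOH), 25 °C; NaHCO3; SiO2 chromatography
Reagents that add atoms: methanol, CO
Why: Acid-catalysed peroxyketalisation through the cyclic peroxycarbenium ion, combined with acidolysis of the tert-butyl ester and Fischer esterification, lets methanol deliver both methyl groups in one operation; C-6 forms under equilibrating conditions (anomeric preference puts OMe pseudo-axial while the arm at C-3 can sit either way, so neither epimer should dominate), the wanted isomer 17 is separated on silica from its C-6 epimer, and that epimer is returned to the same conditions, which re-equilibrate only the ketal carbon.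

**Step 7**
Reactants: 17 methyl 2-[(3S*,6R*)-6-hexadecyl-6-methoxy-3,6-dihydro-1,2-dioxin-3-yl]acetate (racemate)
Product: 18 methyl 2-[(3S,6R)-6-hexadecyl-6-methoxy-3,6-dihydro-1,2-dioxin-3-yl]acetate
Conditions: preparative SFC, amylose tris(3,5-dimethylphenylcarbamate) phase, CO2/i-PrOH, 30 °C
Reagents that add atoms: none
Why: Resolution of a racemate by chromatography on a chiral stationary phase: the enantiomers of this neutral peroxy ketal differ in their fit to the helical amylose carbamate, no reagent touches the O–O bond or the ketal, and both stereocentres are configurationally stable under neutral conditions, so the (3S,6R) enantiomer should be obtained as a single stereoisomer (to be assigned by anomalous-dispersion X-ray analysis or by comparison of calculated and recorded chiroptical data).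

**Compound list**

1 | cyclobutanone | O=C1CCC1 | starting material
2 | cyclobutanone N,N-dimethylhydrazone | CN(C)N=C1CCC1 | intermediate
3 | tert-butyl bromoacetate | CC(C)(C)OC(=O)CBr | starting material
4 | lithiated hydrazone (lithium azaenolate of 2) | [Li+].CN(C)[N-]C1=CCC1 | intermediate
5 | tert-butyl 2-[2-(2,2-dimethylhydrazinylidene)cyclobutyl]acetate (racemic) | CN(C)N=C1CCC1CC(=O)OC(C)(C)C | intermediate
6 | tert-butyl 2-(2-oxocyclobutyl)acetate (racemic) | O=C1CCC1CC(=O)OC(C)(C)C | intermediate
7 | lithium enolate of 6 (toward the ring CH2) | [Li+].[O-]C1=CCC1CC(=O)OC(C)(C)C | intermediate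
8 | tert-butyl 2-[3-(N-tert-butyl-S-phenylsulfinimidoyl)-2-oxocyclobutyl]acetate (diastereomer mixture) | O=C1C(CC(=O)OC(C)(C)C)CC1S(=NC(C)(C)C)c2ccccc2 | intermediate
9 | tert-butyl 2-(2-oxocyclobut-3-en-1-yl)acetate (racemic) | O=C1C=CC1CC(=O)OC(C)(C)C | intermediate
10 | 1-bromohexadecane | CCCCCCCCCCCCCCCCBr | starting material
11 | hexadecylmagnesium bromide | CCCCCCCCCCCCCCCC[Mg]Br | intermediate
12 | tert-butyl 2-(2-hexadecyl-2-hydroxycyclobut-3-en-1-yl)acetate (two racemic diastereomers) | CCCCCCCCCCCCCCCCC1(O)C=CC1CC(=O)OC(C)(C)C | intermediate
13 | tert-butyl (4Z)-3-hydroperoxy-6-oxodocos-4-enoate (racemic) | CCCCCCCCCCCCCCCCC(=O)/C=C\C(OO)CC(=O)OC(C)(C)C | intermediate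
14 | tert-butyl 2-(6-hexadecyl-6-hydroxy-3,6-dihydro-1,2-dioxin-3-yl)acetate (racemic, hemiketal epimers) | CCCCCCCCCCCCCCCCC1(O)C=CC(CC(=O)OC(C)(C)C)OO1 | intermediate
15 | tert-butyl 2-(6-hexadecyl-6-methoxy-3,6-dihydro-1,2-dioxin-3-yl)acetate (racemic, ketal epimers) | CCCCCCCCCCCCCCCCC1(OC)C=CC(CC(=O)OC(C)(C)C)OO1 | intermediate
16 | 2-(6-hexadecyl-6-methoxy-3,6-dihydro-1,2-dioxin-3-yl)acetic acid (racemic, ketal epimers) | CCCCCCCCCCCCCCCCC1(OC)C=CC(CC(=O)O)OO1 | intermediate
17 | methyl 2-[(3S*,6R*)-6-hexadecyl-6-methoxy-3,6-dihydro-1,2-dioxin-3-yl]acetate (racemate, both enantiomers drawn) | CCCCCCCCCCCCCCCC[C@]1(OC)C=C[C@H](CC(=O)OC)OO1.CCCCCCCCCCCCCCCC[C@@]1(OC)C=C[C@@H](CC(=O)OC)OO1 | intermediate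
18 | methyl 2-[(3S,6R)-6-hexadecyl-6-methoxy-3,6-dihydro-1,2-dioxin-3-yl]acetate | CCCCCCCCCCCCCCCC[C@]1(OC)C=C[C@H](CC(=O)OC)OO1 | target

**Step count and risks**

Total step count: 7. Longest linear sequence: 7 steps (1 → 18).

Steps most likely to fail:

Step 5 (Proposed new method). Electrocyclic opening of the cobalt alkoxide may outrun radical β-scission, so that the Z geometry is lost and the hydroperoxide cannot close. The allyl radical may also be oxygenated next to the ketone, or divalent cobalt may open the product peroxide by electron transfer. The fallback uses known chemistry, sets out from 12 and returns to 14. Heating 12 in toluene at 90 °C should open the ring by thermal conrotatory 4π electrocyclic ring opening, and the dienol should ketonise to the β,γ-unsaturated ketone tert-butyl (3E)-6-oxodocos-3-enoate F1. A Schenck ene reaction of F1 with singlet oxygen (O2, tetraphenylporphyrin, hν, CH2Cl2, 0 °C) should move the double bond into conjugation and give tert-butyl (4E)-3-hydroperoxy-6-oxodocos-4-enoate F2, with the regioisomeric ene product removed by chromatography. Irradiation of F2 (350 nm, benzene) should isomerise E to Z; the Z isomer 13 is drained from the photoequilibrium by closing to 14.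

Step 3. The free cyclobutenone may polymerise or suffer conjugate addition during its formation and handling, or deprotonation may occur on the substituted side. The fallback sets out from 6 and returns to 12 without ever freeing the enone. The kinetic enolate of 6 (LiN(i-Pr)2, THF, −78 °C) is selenenylated with PhSeBr to tert-butyl 2-[2-oxo-3-(phenylselanyl)cyclobutyl]acetate F3. The organocerium reagent made from 11 and CeCl3 (THF, −78 °C) then adds to the ketone to give tert-butyl 2-[2-hexadecyl-2-hydroxy-3-(phenylselanyl)cyclobutyl]acetate F4. Oxidation with H2O2 (CH2Cl2, pyridine, 0 °C) and selenoxide syn-elimination, which can only go toward the ring CH2, should give the allylic alcohol 12.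

Step 6. The long acid exposure needed to cleave the tert-butyl ester may fragment the peroxide (Hock-type cleavage), or the ester exchange may stay incomplete. The fallback sets out from 14 and returns to 17 through separate mild operations. Brief treatment with TFA in CH2Cl2 at 0 °C should cleave the ester to 2-(6-hexadecyl-6-hydroxy-3,6-dihydro-1,2-dioxin-3-yl)acetic acid F5. Me3SiCHN2 in toluene/MeOH should give methyl 2-(6-hexadecyl-6-hydroxy-3,6-dihydro-1,2-dioxin-3-yl)acetate F6. Short ketalisation of F6 (MeOH, pyridinium tosylate, 25 °C) should then give 17 together with its C-6 epimer, which is separated on silica and re-equilibrated under the same conditions.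

**Further compounds**

F1 | step 5 | tert-butyl (3E)-6-oxodocos-3-enoate | CCCCCCCCCCCCCCCCC(=O)C/C=C/CC(=O)OC(C)(C)C
F2 | step 5 | tert-butyl (4E)-3-hydroperoxy-6-oxodocos-4-enoate (racemic) | CCCCCCCCCCCCCCCCC(=O)/C=C/C(OO)CC(=O)OC(C)(C)C
F3 | step 3 | tert-butyl 2-[2-oxo-3-(phenylselanyl)cyclobutyl]acetate (diastereomer mixture) | O=C1C([Se]c2ccccc2)CC1CC(=O)OC(C)(C)C
F4 | step 3 | tert-butyl 2-[2-hexadecyl-2-hydroxy-3-(phenylselanyl)cyclobutyl]acetate (diastereomer mixture) | CCCCCCCCCCCCCCCCC1(O)C([Se]c2ccccc2)CC1CC(=O)OC(C)(C)C
F5 | step 6 | 2-(6-hexadecyl-6-hydroxy-3,6-dihydro-1,2-dioxin-3-yl)acetic acid (racemic, hemiketal epimers) | CCCCCCCCCCCCCCCCC1(O)C=CC(CC(=O)O)OO1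
F6 | step 6 | methyl 2-(6-hexadecyl-6-hydroxy-3,6-dihydro-1,2-dioxin-3-yl)acetate (racemic, hemiketal epimers) | CCCCCCCCCCCCCCCCC1(O)C=CC(CC(=O)OC)OO1
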